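**Remark (assumption):** The stereodescriptors of the target SMILES are read as (2S,3R,2''R,3''S), that is, H2/H3 and H2''/H3'' trans in each ring C and the two halves mirror images (meso, achiral). Compounds 1 and 4 are treated as catalogue compounds.

**Numbering used throughout:** 1 4'-(benzyloxy)acetophenone; 2 its lithium enolate; 3 the 1,4-diketone; 4 the fluorobenzoic acid; 5 its chloride; 6 bis(enolate) of 3; 7 tetraketone; 8 tetra-O-benzyl-3,3''-biflavone; 9 bis(enolate) from reduction; 10 biflavanone mixture; 11 meso trans,trans biflavanone; 12 target.

## Analysis of the target

The target is a 3,3''-biflavanone: two 7-hydroxy-2-(4-hydroxyphenyl)chroman-4-one units (rings A and C fused, ring B on C2; doubly primed locants for the second half) joined by a single bond between C3 and C3''. It carries four contiguous stereocentres, C2, C3, C3'' and C2''. In each ring C the aryl group and the other flavanone unit are trans, and the two halves have opposite configuration, so the molecule is the meso diastereomer and not the C2-symmetric racemic one. Each ring C is a β-aryloxy ketone whose C2–O1 bond is benzylic and para-oxygenated: base can open it by retro-oxa-Michael reaction and strong acid can ionise it, and either event scrambles C2, while C3 and C3'' are enolisable. C4, C3, C3'' and C4'' also make up a 1,4-diketone that strong acid could cyclodehydrate to a furan, and the four phenols need protecting groups that leave without acid or base. The difficulty lies in the congested C3–C3'' bond between two secondary carbons and in the relative configuration across it, which nothing in a flavanone monomer controls. The strategy rests on reading the chain O1–C2–C3–C3''–C2''–O1'' as a symmetric 1,4-diaryl-1,4-diketone: its carbonyl carbons are C2 and C2'', its carbonyl oxygens are O1 and O1'', its α-carbons are C3 and C3'', and each ring B already sits on its carbonyl carbon. Each half then lacks only C4 with ring A, that is, a 2-fluoroaroyl group that delivers C4 to the α-carbon and offers C8a to the enolate oxygen.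

## Retrosynthetic reasoning

**12 to 11.** The last disconnection is of the four phenolic O–benzyl bonds. Methyl ethers would pass through every step equally well, but removing them needs a strong Lewis or Brønsted acid. Such an acid can ionise the C2–O1 and C2''–O1'' bonds or dehydrate the 1,4-diketone, and would undo the separation of diastereomers made one step earlier. Benzyl ethers leave by neutral hydrogenolysis, which touches neither C2 nor C3. The price is that the diketone cannot be made by a Lewis-acid acylation of an aryl ether, so it is assembled differently (see the disconnection of 3).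

**11 to 10 to 8.** All four stereocentres are removed together by restoring the C2=C3 and C2''=C3'' double bonds; the bonds cut are C2–H, C3–H, C2''–H and C3''–H. In the forward direction a double conjugate hydride reduction of biflavone 8 gives the mixture 10 through bis(enolate) 9, and epimerisation at C3 and C3'' brings each ring to trans. The gain is that both rings C can be built at the aromatic oxidation level, where nothing can epimerise, eliminate or open. The loss is control over C2 against C2'': only the portion of 10 with the unlike pairing leads to 11, so a diastereomer separation is unavoidable. A chiral reducing agent would not help, because the meso pairing requires opposite configurations in the two halves.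

**8 to 3 and two molecules of 5.** This is the key disconnection. In each half the C3–C4 bond and the O1–C8a bond are cut (C3''–C4'' and O1''–C8a'' in the other), which releases two 2-fluoroaroyl units 5 and the symmetric diketone 3. The cut is made here because 3 already holds C2, C3, C3'', C2'', both oxygens O1 and O1'' and both rings B, so four bonds and two rings come from one three-component operation. In the forward direction the α-carbons of 3 must be acylated on carbon twice (through 6 to tetraketone 7), and each enolate oxygen must then displace fluoride. Because every acylation creates an acidic 1,3-diketone, four equivalents of base are needed, not two.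

**3 to 1.** The C3–C3'' bond is cut in the middle, giving two molecules of ketone 1. The forward reaction is an oxidative homocoupling of enolate 2; the coupling is symmetric, so there is no cross-coupling problem. The most congested bond of the target is thereby made first, between two unhindered methyl-derived carbons.

**5 to 4.** The C–Cl bond of the acid chloride is traced back to the carboxylic acid 4. The fluorine ortho and the benzyloxy group para to the carboxyl carbon place O1 at C8a and the oxygen substituent at C7.

## Alternatives that were turned down

**Alternative 1:** The disconnection is C3–C4 and C3''–C4'', both formed from aldehyde carbons onto the two carbons of an alkyne that becomes C3–C3''. The substrate is the meso bis(aryl ether) dialdehyde A2 (1,4-bis[4-(benzyloxy)phenyl]but-2-yne-1,4-diol etherified twice with 4-(benzyloxy)-2-hydroxybenzaldehyde units). In the forward key step the carbene from 3-benzyl-5-(2-hydroxyethyl)-4-methylthiazolium chloride and K2CO3 turns one aldehyde into an acyl-anion equivalent that adds across the alkyne (hydroacylation), and the second aldehyde then adds to the new exocyclic enone (Stetter reaction), giving the tetra-O-benzyl biflavanone A1, which is the same compound as 11.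

- In its favour: C2 and C2'' are fixed in A2 before the rings form, so the meso pairing is built in and not separated out. On this point the alternative is stronger than the chosen route. It also arrives at the flavanone oxidation level without a reduction.
- Against it, the substrate: A2 contains two aryl ether stereocentres that are both benzylic and propargylic. Etherification at such carbons invites ionisation, SN2' attack and elimination, and the parent ynediol forms as a meso/racemic mixture, so the separation problem is only moved upstream.
- Against it, the cascade: under K2CO3 the C2–H of A2 is acidic enough for propargyl–allenyl isomerisation. After the first hydroacylation the exocyclic C3=C3'' enone can slip into the endocyclic chromone, a thermodynamic sink that erases C2, or can expel the allylic aryloxide at C2''. Hydroacylation of a hindered internal alkyne is also at the edge of that reaction.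
- Comparison: the step count is similar (about six to seven), but the risk is spread over the substrate synthesis and the cascade. The chosen route makes the rings where no stereocentre exists and reaches its precursor in one step.

**Alternative 2:** The disconnection is C2–C3 and C2''–C3'', formed by a Diels–Alder reaction between diene A3, (1E,3E)-1,4-bis(4-methoxyphenyl)buta-1,3-diene, and dienophile A4, (Z)-1,4-bis(2-fluoro-4-methoxyphenyl)but-2-ene-1,4-dione. The endo cycloaddition gives the all-cis cyclohexene A5, in which a CH=CH bridge ties C2 to C2''. The bridge must then be excised: oxidative cleavage of the alkene, Baeyer–Villiger migration at both formyl groups with retention, hydrolysis, and closure of rings C by SNAr of the C2 and C2'' alkoxides onto the fluoroarenes.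

- In its favour: suprafacial addition to the E,E-diene places C2 and C2'' cis on the ring, which translates into the meso pairing with certainty. All four stereocentres are set in one concerted step in the correct relative configuration. This is stronger stereocontrol than the chosen route offers.
- Against it, the cycloaddition: 1,4-diarylbutadienes are sluggish dienes, and cis-diaroylethylenes isomerise to trans under the heat they would need.
- Against it, the excision: after cleavage C2 and C2'' are α-aryl aldehyde carbons within a γ-keto aldehyde, the most epimerisable and cyclisation-prone form they could take. The Baeyer–Villiger step must choose the formyl groups over two electron-rich aryl ketones. The β-hydroxy ketone alkoxides can fragment by retro-aldol reaction in competition with ring closure. The methyl ethers finally require a Lewis-acid demethylation on the finished flavanone.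
- Comparison: roughly nine to ten steps against six. The chosen route gives up the built-in meso pairing and offers in its place a short sequence in which the stereocentres appear only after all skeletal bonds exist.

**Alternative 3:** The disconnection is C4–C4a and C4''–C4a''. The meso succinic diacid A6, 2,3-bis[(3-methoxyphenoxy)(4-methoxyphenyl)methyl]butanedioic acid, is activated as its bis(acid chloride) with (COCl)2 and closed by an SnCl4-mediated double intramolecular Friedel–Crafts acylation of the two 3-methoxyphenyl ethers to give the tetra-O-methyl biflavanone A7.

- In its favour: chromanone formation from β-aryloxy acids is classical. Acylation para to the methoxy group gives the 7-oxygenation pattern. The ring closure creates no stereocentre and needs no later reduction.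
- Against it, the precursor: A6 carries all four contiguous stereocentres in an open chain, where no ring thermodynamics help. Making it is a harder stereochemical problem than the target itself.
- Against it, the key step: the para-methoxybenzylic aryl ether bond (the future C2–O1) ionises under a strong Lewis acid or loses the phenol by elimination to a cinnamoyl derivative. A succinic bis(acid chloride) tends towards the five-membered anhydride. Acylation between the two oxygen substituents would give the 5-methoxy isomer. The methyl ethers again need an acidic deprotection at the end.
- Comparison: at least eight steps, with cationic chemistry at C2. The chosen route forms ring C under basic conditions through C–C acylation and SNAr, with no carbocation near C2, and pays with one diastereomer separation.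

Key step: step 3

## Route

**Step 1**
Reactants: 1 1-[4-(benzyloxy)phenyl]ethan-1-one (two molecules)
Product: 3 1,4-bis[4-(benzyloxy)phenyl]butane-1,4-dione, via lithium 1-[4-(benzyloxy)phenyl]ethenolate 2 (not isolated)
Conditions: LiN(i-Pr)2 (1.1 equiv), THF, −78 °C; CuCl2 (1.1 equiv), DMF, −78 °C → rt
Reagents that add atoms: none
Why: Oxidative homocoupling of a ketone lithium enolate: divalent copper oxidises enolate 2 by one electron and the α-keto radical (or copper enolate) dimerises at carbon, forming the future C3–C3'' bond; a methyl aryl ketone has a single enolisable site, so only the symmetric 1,4-diketone can result and no stereocentre is formed.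

**Step 2**
Reactants: 4 4-(benzyloxy)-2-fluorobenzoic acid
Product: 5 4-(benzyloxy)-2-fluorobenzoyl chloride
Conditions: (COCl)2, DMF (cat.), CH2Cl2, 0 °C → rt
Reagents that add atoms: oxalyl chloride, O=C(Cl)C(Cl)=O
Why: Acid chloride formation through the Vilsmeier-type chloroiminium species from DMF and oxalyl chloride; the mild, non-nucleophilic conditions leave the benzyl ether and the aryl fluoride untouched, and the crude chloride is used directly.

**Step 3**
Reactants: 3 1,4-bis[4-(benzyloxy)phenyl]butane-1,4-dione; 5 4-(benzyloxy)-2-fluorobenzoyl chloride (two molecules)
Product: 8 7,7''-bis(benzyloxy)-2,2''-bis[4-(benzyloxy)phenyl]-4H,4''H-[3,3''-bichromene]-4,4''-dione, via dilithium 1,4-bis[4-(benzyloxy)phenyl]buta-1,3-diene-1,4-diolate 6 (not isolated), via 2,3-bis[4-(benzyloxy)-2-fluorobenzoyl]-1,4-bis[4-(benzyloxy)phenyl]butane-1,4-dione 7 (not isolated)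
Conditions: LiN(SiMe3)2 (4.4 equiv), THF–toluene, −78 → 0 °C; 5 (2.2 equiv), −78 °C → rt; aq. NH4Cl; then K2CO3, DMF, 100 °C
Reagents that add atoms: none
Why: This is Claisen-type enolate C-acylation followed by intramolecular SNAr, the known flavone synthesis from aryl ketone enolates and 2-fluorobenzoyl chlorides, run here at both ends of 3. LiN(SiMe3)2 converts 3 into the bis(enolate) 6, whose α-carbons attack two molecules of 5 to form C3–C4 and C3''–C4''; each new 1,3-diketone is more acidic than 3, so two further equivalents of base hold 7 as its bis(diketonate) and keep unreacted enolate from being quenched. C- over O-acylation is favoured by the tight lithium enolate aggregate in a weakly polar medium at low temperature and is made irreversible by diketonate formation, and in the half-acylated intermediate the remaining ketone enolate is more nucleophilic than the diketonate carbon, so the second acyl group goes to C3'' and not back to C3. After the buffered quench, K2CO3 in DMF regenerates the diketonates, and in each half the enolate oxygen that was a carbonyl oxygen of 3 adds to the fluorine-bearing carbon, which is activated by the ortho ketone while the benzyloxy group, meta to fluorine, sits on no carbon that carries charge in the Meisenheimer intermediate; loss of fluoride forms O1–C8a and O1''–C8a''. Both rings C close in the same way, as six-membered addition–elimination closures (formally 6-exo-trig at the arene carbon); the other enolate oxygen could only form a four-membered ring and attack on the remote fluoroarene a seven-membered one, which fixes the regiochemistry. No stereocentre is formed, since C2, C3, C3'' and C2'' all end up trigonal. Strong acid is kept away throughout because 7 is a 1,4-diketone that could cyclodehydrate to a furan (Paal–Knorr).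

**Step 4**
Reactants: 8 7,7''-bis(benzyloxy)-2,2''-bis[4-(benzyloxy)phenyl]-4H,4''H-[3,3''-bichromene]-4,4''-dione
Product: 10 7,7''-bis(benzyloxy)-2,2''-bis[4-(benzyloxy)phenyl]-[3,3''-bichromane]-4,4''-dione (mixture of diastereomers), via dilithium 7,7''-bis(benzyloxy)-2,2''-bis[4-(benzyloxy)phenyl]-2H,2''H-[3,3''-bichromene]-4,4''-diolate 9 (not isolated)
Conditions: LiBH(s-Bu)3 (2.5 equiv), THF, −78 → −40 °C, Ar; then degassed aq. NH4Cl
Reagents that add atoms: none
Why: Conjugate (1,4-) hydride reduction of the two chromone enones by LiBH(s-Bu)3, a known way from flavones to flavanones: hydride adds at C2 and C2'' to give bis(enolate) 9, which is protonated at C3 and C3'' on quench. C2 and C2'' are created without mutual control because the first lies four atoms from the second enone, so both the like and the unlike pairing are expected, and C3/C3'' are set only provisionally by kinetic protonation. The non-oxidative, oxygen-free work-up protects the electron-rich bis(enolate) and the base-sensitive flavanone rings.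

**Step 5**
Reactants: 10 7,7''-bis(benzyloxy)-2,2''-bis[4-(benzyloxy)phenyl]-[3,3''-bichromane]-4,4''-dione (mixture of diastereomers)
Product: 11 meso-(2S,3R,2''R,3''S)-7,7''-bis(benzyloxy)-2,2''-bis[4-(benzyloxy)phenyl]-[3,3''-bichromane]-4,4''-dione
Conditions: p-TsOH·H2O (cat.), CHCl3, 40 °C; then SiO2 chromatography and crystallisation
Reagents that add atoms: none
Why: Acid-catalysed keto–enol epimerisation acts only at C3 and C3'' and moves each ring C to the more stable 2,3-trans arrangement with the C2 aryl group and the C3 substituent both equatorial (thermodynamic control). C2 and C2'' are not touched, so the unlike-paired part of 10 converges on meso 11 and the like-paired part on the racemic (2S,3R,2''S,3''R)/(2R,3S,2''R,3''S) trans,trans diastereomer, which is removed by chromatography and crystallisation. The acid is catalytic and the temperature low so that neither ring opening nor furan formation from the 1,4-diketone is provoked.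

**Step 6**
Reactants: 11 meso-(2S,3R,2''R,3''S)-7,7''-bis(benzyloxy)-2,2''-bis[4-(benzyloxy)phenyl]-[3,3''-bichromane]-4,4''-dione
Product: 12 meso-(2S,3R,2''R,3''S)-7,7''-dihydroxy-2,2''-bis(4-hydroxyphenyl)-[3,3''-bichromane]-4,4''-dione (CNP0231820.1)
Conditions: H2 (1 atm), Pd/C, THF–MeOH, rt
Reagents that add atoms: none
Why: Catalytic hydrogenolysis of four aryl benzyl ethers under neutral conditions; with neither acid nor base present, C2/C2'' (benzylic, β to the ketone) and C3/C3'' keep their configuration. The electron-rich aryl ketones and the cyclic C2–O1 bonds are expected to react far more slowly than the O-benzyl groups, so the reaction is stopped when debenzylation is complete.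

## Compound list

1 | 1-[4-(benzyloxy)phenyl]ethan-1-one | CC(=O)c1ccc(OCc2ccccc2)cc1 | starting material
2 | lithium 1-[4-(benzyloxy)phenyl]ethenolate | [Li+].[O-]C(=C)c1ccc(OCc2ccccc2)cc1 | intermediate
3 | 1,4-bis[4-(benzyloxy)phenyl]butane-1,4-dione | O=C(CCC(=O)c1ccc(OCc2ccccc2)cc1)c1ccc(OCc2ccccc2)cc1 | intermediate
4 | 4-(benzyloxy)-2-fluorobenzoic acid | OC(=O)c1ccc(OCc2ccccc2)cc1F | starting material
5 | 4-(benzyloxy)-2-fluorobenzoyl chloride | O=C(Cl)c1ccc(OCc2ccccc2)cc1F | intermediate
6 | dilithium 1,4-bis[4-(benzyloxy)phenyl]buta-1,3-diene-1,4-diolate (double-bond geometry not defined) | [Li+].[Li+].[O-]C(=CC=C([O-])c1ccc(OCc2ccccc2)cc1)c1ccc(OCc2ccccc2)cc1 | intermediate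
7 | 2,3-bis[4-(benzyloxy)-2-fluorobenzoyl]-1,4-bis[4-(benzyloxy)phenyl]butane-1,4-dione (enolisable; stereocentres not defined) | O=C(c1ccc(OCc2ccccc2)cc1)C(C(=O)c1ccc(OCc2ccccc2)cc1F)C(C(=O)c1ccc(OCc2ccccc2)cc1)C(=O)c1ccc(OCc2ccccc2)cc1F | intermediate
8 | 7,7''-bis(benzyloxy)-2,2''-bis[4-(benzyloxy)phenyl]-4H,4''H-[3,3''-bichromene]-4,4''-dione (no stereocentre) | O=c1c(-c2c(-c3ccc(OCc4ccccc4)cc3)oc3cc(OCc4ccccc4)ccc3c2=O)c(-c2ccc(OCc3ccccc3)cc2)oc2cc(OCc3ccccc3)ccc12 | intermediate
9 | dilithium 7,7''-bis(benzyloxy)-2,2''-bis[4-(benzyloxy)phenyl]-2H,2''H-[3,3''-bichromene]-4,4''-diolate (C2/C2'' mixture) | [Li+].[Li+].[O-]C1=C(C2=C([O-])c3ccc(OCc4ccccc4)cc3OC2c2ccc(OCc3ccccc3)cc2)C(c2ccc(OCc3ccccc3)cc2)Oc2cc(OCc3ccccc3)ccc12 | intermediate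
10 | 7,7''-bis(benzyloxy)-2,2''-bis[4-(benzyloxy)phenyl]-[3,3''-bichromane]-4,4''-dione (mixture of diastereomers; stereocentres not defined) | O=C1c2ccc(OCc3ccccc3)cc2OC(c2ccc(OCc3ccccc3)cc2)C1C1C(=O)c2ccc(OCc3ccccc3)cc2OC1c1ccc(OCc2ccccc2)cc1 | intermediate
11 | meso-(2S,3R,2''R,3''S)-7,7''-bis(benzyloxy)-2,2''-bis[4-(benzyloxy)phenyl]-[3,3''-bichromane]-4,4''-dione (trans,trans) | O=C1c2ccc(OCc3ccccc3)cc2O[C@H](c2ccc(OCc3ccccc3)cc2)[C@H]1[C@@H]1C(=O)c2ccc(OCc3ccccc3)cc2O[C@H]1c1ccc(OCc2ccccc2)cc1 | intermediate
12 | meso-(2S,3R,2''R,3''S)-7,7''-dihydroxy-2,2''-bis(4-hydroxyphenyl)-[3,3''-bichromane]-4,4''-dione | O=C1c2ccc(O)cc2O[C@H](c2ccc(O)cc2)[C@H]1[C@@H]1C(=O)c2ccc(O)cc2O[C@H]1c1ccc(O)cc1 | target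

## Step count and least certain steps

Total: 6 steps. Longest linear sequence: 5 steps (1 → 3 → 8 → 10 → 11 → 12); step 2 is a one-step side branch.

**Step 3 (key step).** The most likely failure is incomplete or misdirected acylation: O-acylation of the enolates, quenching of the second enolate by the first-formed diketone, or consumption of 5 by the amide base, which leaves material annulated on one side only. The fallback stops relying on acylation at both ends of a preformed C3–C3'' bond and makes tetraketone 7 by oxidative dimerisation. It sets out from 1 and 5. The lithium enolate of 1 (LiN(SiMe3)2, THF, −78 °C) is C-acylated once with 5 to give 1-[4-(benzyloxy)-2-fluorophenyl]-3-[4-(benzyloxy)phenyl]propane-1,3-dione F1. Its sodium salt (NaH, THF, 0 °C) is coupled at the central carbon with I2 (0.5 equiv), the classical route to tetraacylethanes, which gives 7. Cyclisation with K2CO3 in DMF as in step 3 then returns to the route at 8.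

**Step 4.** The most likely failure is stalled conjugate addition: C2 and C2'' are fully substituted and flanked by an aryl group and the other chromone, the hydride donor is bulky, and the enolate formed in the first half donates electron density towards the second enone; 1,2-reduction may then compete. The fallback is exhaustive reduction followed by re-oxidation, starting from 8. NaBH4 in THF–EtOH at reflux, a small hydride donor in a protic medium that protonates each enolate as it forms, takes both chromones through conjugate and then carbonyl reduction to 7,7''-bis(benzyloxy)-2,2''-bis[4-(benzyloxy)phenyl]-[3,3''-bichromane]-4,4''-diol F2 (mixture of stereoisomers; the C4/C4'' configuration is irrelevant). Dess–Martin periodinane (CH2Cl2, NaHCO3) re-oxidises both benzylic alcohols and comes back to the route at 10.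

**Step 5.** The most likely failure is an unfavourable or poorly separable distribution of the meso and the racemic trans,trans diastereomer, because nothing in 8 biases the pairing of C2 with C2''; slow epimerisation at the crowded C3/C3'' is a second possibility. The fallback replaces α-epimerisation alone by ring–chain equilibration, which also moves C2 and C2''. It sets out from 10, in practice from the like-paired material that is left once 11 has been taken out. A catalytic amidine base (DBU, THF, 50 °C) reversibly opens one ring C at a time by β-elimination of the ring A phenoxide. This gives the 2'-hydroxychalcone-type enone 7-(benzyloxy)-3-{3-[4-(benzyloxy)-2-hydroxyphenyl]-1-[4-(benzyloxy)phenyl]-3-oxoprop-1-en-2-yl}-2-[4-(benzyloxy)phenyl]chroman-4-one F3 (not isolated), which recloses by oxa-Michael addition with either configuration at C2. The material so obtained is again the full diastereomer mixture 10, where the fallback comes back to the route; it re-enters step 5 to deliver further 11.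

**Step 1.** The most likely failure is diversion of the enolate into α-chlorination or aldol self-condensation instead of dimerisation. The fallback replaces the one-electron coupling by a two-electron C–C bond formation and sets out from 1. α-Bromination (CuBr2, EtOAc–CHCl3, reflux) gives 2-bromo-1-[4-(benzyloxy)phenyl]ethan-1-one F4. Zinc-enolate coupling of F4 with a second equivalent of 1 (ZnCl2, Et2NH, t-BuOH, toluene, rt), a known direct union of methyl ketones with α-bromomethyl ketones, returns to the route at 3.

**Step 6.** The most likely failure is loss of chemoselectivity on the catalyst: hydrogenolytic opening of the benzylic C2–O1 and C2''–O1'' bonds, reduction of the C4/C4'' carbonyl groups, or incomplete debenzylation of a poorly soluble substrate. The fallback changes from reductive to Lewis-acid cleavage and sets out from 11. BCl3 with pentamethylbenzene as a non-basic cation scavenger (CH2Cl2, −78 °C) removes aryl benzyl ethers at a temperature at which ionisation of the ring C ether should remain slow, and gives 12 directly.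

## Further compounds

F1 | step 3 | 1-[4-(benzyloxy)-2-fluorophenyl]-3-[4-(benzyloxy)phenyl]propane-1,3-dione | O=C(CC(=O)c1ccc(OCc2ccccc2)cc1F)c1ccc(OCc2ccccc2)cc1
F2 | step 4 | 7,7''-bis(benzyloxy)-2,2''-bis[4-(benzyloxy)phenyl]-[3,3''-bichromane]-4,4''-diol (mixture of stereoisomers; stereocentres not defined) | OC1c2ccc(OCc3ccccc3)cc2OC(c2ccc(OCc3ccccc3)cc2)C1C1C(O)c2ccc(OCc3ccccc3)cc2OC1c1ccc(OCc2ccccc2)cc1
F3 | step 5 | 7-(benzyloxy)-3-{3-[4-(benzyloxy)-2-hydroxyphenyl]-1-[4-(benzyloxy)phenyl]-3-oxoprop-1-en-2-yl}-2-[4-(benzyloxy)phenyl]chroman-4-one (transient; alkene geometry and stereocentres not defined) | O=C(c1ccc(OCc2ccccc2)cc1O)C(=Cc1ccc(OCc2ccccc2)cc1)C1C(=O)c2ccc(OCc3ccccc3)cc2OC1c1ccc(OCc2ccccc2)cc1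
F4 | step 1 | 2-bromo-1-[4-(benzyloxy)phenyl]ethan-1-one | O=C(CBr)c1ccc(OCc2ccccc2)cc1
F0 | step 6 | none | none
A1 | alternative 1 | meso trans,trans 7,7''-bis(benzyloxy)-2,2''-bis[4-(benzyloxy)phenyl]-[3,3''-bichromane]-4,4''-dione (identical with 11) | O=C1c2ccc(OCc3ccccc3)cc2O[C@H](c2ccc(OCc3ccccc3)cc2)[C@H]1[C@@H]1C(=O)c2ccc(OCc3ccccc3)cc2O[C@H]1c1ccc(OCc2ccccc2)cc1
A2 | alternative 1 | meso 2,2'-{[1,4-bis[4-(benzyloxy)phenyl]but-2-yne-1,4-diyl]bis(oxy)}bis[4-(benzyloxy)benzaldehyde] | O=Cc1ccc(OCc2ccccc2)cc1O[C@H](c1ccc(OCc2ccccc2)cc1)C#C[C@@H](Oc1cc(OCc2ccccc2)ccc1C=O)c1ccc(OCc2ccccc2)cc1
A3 | alternative 2 | (1E,3E)-1,4-bis(4-methoxyphenyl)buta-1,3-diene | COc1ccc(/C=C/C=C/c2ccc(OC)cc2)cc1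
A4 | alternative 2 | (Z)-1,4-bis(2-fluoro-4-methoxyphenyl)but-2-ene-1,4-dione | COc1ccc(C(=O)/C=C\C(=O)c2ccc(OC)cc2F)c(F)c1
A5 | alternative 2 | all-cis 4,5-bis(2-fluoro-4-methoxybenzoyl)-3,6-bis(4-methoxyphenyl)cyclohexene (meso) | COc1ccc(cc1)[C@@H]1C=C[C@H](c2ccc(OC)cc2)[C@H](C(=O)c2ccc(OC)cc2F)[C@@H]1C(=O)c1ccc(OC)cc1F
A6 | alternative 3 | meso 2,3-bis[(3-methoxyphenoxy)(4-methoxyphenyl)methyl]butanedioic acid | COc1cccc(O[C@H](c2ccc(OC)cc2)[C@H](C(O)=O)[C@H](C(O)=O)[C@@H](Oc2cccc(OC)c2)c2ccc(OC)cc2)c1
A7 | alternative 3 | meso trans,trans 7,7''-dimethoxy-2,2''-bis(4-methoxyphenyl)-[3,3''-bichromane]-4,4''-dione | O=C1c2ccc(OC)cc2O[C@H](c2ccc(OC)cc2)[C@H]1[C@@H]1C(=O)c2ccc(OC)cc2O[C@H]1c1ccc(OC)cc1
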